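**Retrosynthetic overview**

1. Target 19 comes from its bis-benzyl ether 18 (debenzylation), and 18 from phthalide 16: the C1 carboxyl and the C6 pentanoyl group of ring A are masked together as a 3-butylphthalide that is opened and oxidised late.
2. Ring B is made by aromatising a cyclohexane-1,3-dione, itself built by a Michael–Dieckmann annulation of aryloxymalonate 9 with (E)-non-3-en-2-one 10 (bonds C1'–C2' and C5'–C6').
3. Feature used: ring B is a 5-alkylresorcinol in which C1' (ether oxygen) lies between C2' (pentyl) and C6' (OH). C1' is therefore the central carbon of a malonate that already carries the ring A oxygen, C6' is one malonate ester carbon, and C2'–C5' are C4–C1 of the enone.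
4. Malonate 9 comes from O-alkylation of 7-hydroxyphthalide 7 with dimethyl chloromalonate; 7 from peri-demethylation of phthalide 6; 6 from ortho-lithiation of amide 2 and pentanal.
5. Ring order: ring A is bought; its lactone ring is closed in step 2; the ring B carbocycle is closed in step 5 and aromatised in step 7; the lactone ring is opened in step 9.

Key step: step 5

Assumption: the target has no stereocentre and is taken as the open keto acid drawn, which may equilibrate with its cyclic lactol tautomer. Compounds 5–17 are racemic at the carbinol/phthalide C3 centre, which is erased in step 9.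

**Route**

Step 1
Reactants: 1 2,4-dimethoxybenzoyl chloride
Product: 2 N,N-diethyl-2,4-dimethoxybenzamide
Conditions: Et2NH (1.2 equiv), 2 M aq. NaOH, CH2Cl2, 0 °C to rt
Reagents that add atoms: diethylamine, CCNCC
Why: Schotten–Baumann acylation of a secondary amine by an aroyl chloride, which installs the tertiary amide needed as directing group.

Step 2
Reactants: 2 N,N-diethyl-2,4-dimethoxybenzamide; 3 pentanal
Product: 6 3-butyl-5,7-dimethoxyphthalide (racemic), via aryllithium 4 (not isolated), via hydroxy amide 5 (not isolated)
Conditions: s-BuLi (1.2 equiv), TMEDA (1.2 equiv), THF, −78 °C; 3, −78 °C to rt; 1 M HCl quench; then TsOH·H2O (0.2 equiv), PhMe, reflux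
Reagents that add atoms: none
Why: Directed ortho-metalation, in which the tertiary amide outranks the methoxy groups so that H6 (not H3 between the two methoxy groups) should be removed, then 1,2-addition to the aldehyde and acid-catalysed lactonisation with loss of diethylamine; C3 is formed racemic, which is acceptable because it becomes the ketone carbon in step 9.

Step 3
Reactants: 6 3-butyl-5,7-dimethoxyphthalide
Product: 7 3-butyl-7-hydroxy-5-methoxyphthalide (racemic)
Conditions: BCl3 (1.2 equiv), CH2Cl2, −78 to 0 °C; then H2O
Reagents that add atoms: none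
Why: Chelation-controlled Lewis-acid ether cleavage, in which BCl3 bound to the lactone carbonyl reaches only the peri methoxy group at C7 through a six-membered chelate, so the C5 methoxy group kept in the target should be untouched.

Step 4
Reactants: 7 3-butyl-7-hydroxy-5-methoxyphthalide; 8 dimethyl 2-chloromalonate
Product: 9 dimethyl 2-[(3-butyl-5-methoxy-1-oxo-1,3-dihydro-2-benzofuran-7-yl)oxy]malonate (racemic; phthalide numbering)
Conditions: K2CO3 (2 equiv), acetone, reflux
Reagents that add atoms: none
Why: Williamson-type O-alkylation of a phenoxide at the sp3 carbon of a 2-halomalonate, the usual way to aryloxymalonates, so the ether bond that ends up between two ortho substituents of ring B needs no hindered aryl–oxygen coupling; the chloromalonate is chosen over the bromo compound to limit halogen transfer to the electron-rich ring.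

Step 5
Reactants: 9 dimethyl 2-[(3-butyl-5-methoxy-1-oxo-1,3-dihydro-2-benzofuran-7-yl)oxy]malonate; 10 (E)-non-3-en-2-one
Product: 12 methyl 1-aryloxy-2,4-dioxo-6-pentylcyclohexane-1-carboxylate (aryl = phthalide unit of 9; mixture of racemic diastereomers), via Michael adduct 11 (not isolated)
Conditions: t-BuOK (1.1 equiv), 10 (1.5 equiv), THF/t-BuOH (5:1), 0 °C to 50 °C; then 1 M HCl to pH 3
Reagents that add atoms: none
Why: Proposed new method: t-BuOK converts 9 into its malonate enolate, which adds to C4 of enone 10 to form bond C1'–C2' (adduct 11); after proton transfer the methyl ketone enolate attacks one of the two ester groups to form bond C5'–C6', and the methoxide released is consumed at once in deprotonating the new 1,3-dione, so the reversible conjugate addition is drained into a stabilised enolate. The closest known reaction is the Michael–Dieckmann annulation of dimethyl malonate with non-3-en-2-one used to make 5-pentylresorcinol, and 2-heteroatom-substituted malonates such as acetamidomalonates are established Michael donors towards beta-substituted enals and enones, but an aryloxymalonate has not been carried through the whole annulation. Ring B closes in a 6-(enolendo)-exo-trig mode. C1' and C2' become stereocentres without control (the remote phthalide centre does not differentiate the enone faces, and either diastereotopic ester can be attacked), which is accepted because both carbons become sp2 on aromatisation. The step needs the malonate anion to react with the enone and not with the lactone carbonyl of ring A: direct attack would have to build a second five-membered ring on the C7–C7a–C1 corner of the phthalide, a badly strained tricycle, and the hindered, poorly nucleophilic base is used in place of methoxide so that the lactone is not opened to a methyl ester that could close to a benzofuran-3-one. The substitution pattern is fixed by connectivity, since only the malonate CH is acidic enough to act as donor, the enone can accept only at its pentyl-bearing carbon, and only the methyl terminus can reach an ester through a six-membered ring.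

Step 6
Reactants: 12 methyl 1-aryloxy-2,4-dioxo-6-pentylcyclohexane-1-carboxylate
Product: 14 4-aryloxy-5-pentylcyclohexane-1,3-dione (aryl = phthalide unit of 9; diastereomer mixture), via hydroxy diacid salt 13 (not isolated)
Conditions: 2 M aq. NaOH, 1,4-dioxane, 90 °C; then 6 M HCl to pH 1, 80 °C
Reagents that add atoms: none
Why: Ester saponification while the dione is protected as its enolate and the lactone as its ring-opened carboxylate, then acidification, which recloses the five-membered lactone and lets the beta-keto acid lose CO2, the classical hydrolysis/decarboxylation of Michael–Dieckmann adducts.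

Step 7
Reactants: 14 4-aryloxy-5-pentylcyclohexane-1,3-dione
Product: 15 3-butyl-7-(2,4-dihydroxy-6-pentylphenoxy)-5-methoxyphthalide (racemic)
Conditions: I2 (0.2 equiv), DMSO, 80 °C
Reagents that add atoms: none
Why: Iodine-catalysed oxidative aromatisation of a cyclohexane-1,3-dione (alpha-iodination, loss of HI, tautomerisation to the resorcinol) with DMSO reoxidising HI to iodine; the stereocentres at C1' and C2' disappear here.

Step 8
Reactants: 15 3-butyl-7-(2,4-dihydroxy-6-pentylphenoxy)-5-methoxyphthalide
Product: 16 7-[2,4-bis(benzyloxy)-6-pentylphenoxy]-3-butyl-5-methoxyphthalide (racemic)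
Conditions: BnBr (2.5 equiv), K2CO3 (3 equiv), DMF, 60 °C
Reagents that add atoms: benzyl bromide, BrCc1ccccc1
Why: Williamson etherification of both phenols; benzyl ethers are chosen because they should withstand hot aqueous KOH and cold permanganate and can be removed at the end without reduction and without releasing formaldehyde next to a free resorcinol.

Step 9
Reactants: 16 7-[2,4-bis(benzyloxy)-6-pentylphenoxy]-3-butyl-5-methoxyphthalide
Product: 18 2-[2,4-bis(benzyloxy)-6-pentylphenoxy]-4-methoxy-6-pentanoylbenzoic acid, via potassium hydroxy carboxylate 17 (not isolated)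
Conditions: KOH (3 equiv), H2O/1,4-dioxane, 80 °C; then KMnO4 (0.8 equiv), 0 °C; then 1 M HCl to pH 2
Reagents that add atoms: potassium hydroxide, [K+].[OH-]
Why: Lactone saponification gives a hydroxy carboxylate that cannot relactonise in base, and alkaline permanganate oxidises its secondary benzylic alcohol to the aryl ketone (the classical conversion of 3-alkylphthalides into 2-acylbenzoic acids), which also removes the last stereocentre.

Step 10
Reactants: 18 2-[2,4-bis(benzyloxy)-6-pentylphenoxy]-4-methoxy-6-pentanoylbenzoic acid
Product: 19 2-(2,4-dihydroxy-6-pentylphenoxy)-4-methoxy-6-pentanoylbenzoic acid (target)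
Conditions: BCl3 (4 equiv), C6HMe5 (6 equiv), CH2Cl2, −78 °C; then H2O
Reagents that add atoms: none
Why: Lewis-acid debenzylation of aryl benzyl ethers by BCl3 at low temperature with pentamethylbenzene as benzyl cation trap, which should spare the ketone, the acid, the diaryl ether and the methoxy group (not ortho to a carbonyl) and prevent C-benzylation of the liberated resorcinol.

**Compound list**

1 | 2,4-dimethoxybenzoyl chloride | COc1ccc(C(=O)Cl)c(OC)c1 | starting material
2 | N,N-diethyl-2,4-dimethoxybenzamide | CCN(CC)C(=O)c1ccc(OC)cc1OC | intermediate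
3 | pentanal | CCCCC=O | starting material
4 | N,N-diethyl-2-lithio-4,6-dimethoxybenzamide | CCN(CC)C(=O)c1c([Li])cc(OC)cc1OC | intermediate
5 | N,N-diethyl-2-(1-hydroxypentyl)-4,6-dimethoxybenzamide (racemic) | CCCCC(O)c1cc(OC)cc(OC)c1C(=O)N(CC)CC | intermediate
6 | 3-butyl-5,7-dimethoxy-2-benzofuran-1(3H)-one (3-butyl-5,7-dimethoxyphthalide, racemic) | CCCCC1OC(=O)c2c(OC)cc(OC)cc21 | intermediate
7 | 3-butyl-7-hydroxy-5-methoxy-2-benzofuran-1(3H)-one (racemic) | CCCCC1OC(=O)c2c(O)cc(OC)cc21 | intermediate
8 | dimethyl 2-chloromalonate | COC(=O)C(Cl)C(=O)OC | starting material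
9 | dimethyl 2-[(3-butyl-5-methoxy-1-oxo-1,3-dihydro-2-benzofuran-7-yl)oxy]malonate (racemic) | CCCCC1OC(=O)c2c(OC(C(=O)OC)C(=O)OC)cc(OC)cc21 | intermediate
10 | (E)-non-3-en-2-one | CCCCC/C=C/C(C)=O | starting material
11 | dimethyl 2-[(3-butyl-5-methoxy-1-oxo-1,3-dihydro-2-benzofuran-7-yl)oxy]-2-(2-oxononan-4-yl)malonate (diastereomer mixture) | CCCCCC(CC(C)=O)C(Oc1cc(OC)cc2c1C(=O)OC2CCCC)(C(=O)OC)C(=O)OC | intermediate
12 | methyl 1-[(3-butyl-5-methoxy-1-oxo-1,3-dihydro-2-benzofuran-7-yl)oxy]-2,4-dioxo-6-pentylcyclohexane-1-carboxylate (mixture of racemic diastereomers; largely enolised; drawn as the triketo form) | CCCCCC1CC(=O)CC(=O)C1(Oc1cc(OC)cc2c1C(=O)OC2CCCC)C(=O)OC | intermediate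
13 | 1-[2-carboxy-3-(1-hydroxypentyl)-5-methoxyphenoxy]-2,4-dioxo-6-pentylcyclohexane-1-carboxylic acid (present as its sodium salts; drawn as the free acid) | CCCCCC1CC(=O)CC(=O)C1(Oc1cc(OC)cc(C(O)CCCC)c1C(=O)O)C(=O)O | intermediate
14 | 4-[(3-butyl-5-methoxy-1-oxo-1,3-dihydro-2-benzofuran-7-yl)oxy]-5-pentylcyclohexane-1,3-dione (diastereomer mixture) | CCCCCC1CC(=O)CC(=O)C1Oc1cc(OC)cc2c1C(=O)OC2CCCC | intermediate
15 | 3-butyl-7-(2,4-dihydroxy-6-pentylphenoxy)-5-methoxy-2-benzofuran-1(3H)-one (racemic) | CCCCCc1cc(O)cc(O)c1Oc1cc(OC)cc2c1C(=O)OC2CCCC | intermediate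
16 | 7-[2,4-bis(benzyloxy)-6-pentylphenoxy]-3-butyl-5-methoxy-2-benzofuran-1(3H)-one (racemic) | CCCCCc1cc(OCc2ccccc2)cc(OCc2ccccc2)c1Oc1cc(OC)cc2c1C(=O)OC2CCCC | intermediate
17 | potassium 2-[2,4-bis(benzyloxy)-6-pentylphenoxy]-6-(1-hydroxypentyl)-4-methoxybenzoate (racemic) | CCCCCc1cc(OCc2ccccc2)cc(OCc2ccccc2)c1Oc1cc(OC)cc(C(O)CCCC)c1C(=O)[O-].[K+] | intermediate
18 | 2-[2,4-bis(benzyloxy)-6-pentylphenoxy]-4-methoxy-6-pentanoylbenzoic acid | CCCCCc1cc(OCc2ccccc2)cc(OCc2ccccc2)c1Oc1cc(OC)cc(C(=O)CCCC)c1C(=O)O | intermediate
19 | 2-(2,4-dihydroxy-6-pentylphenoxy)-4-methoxy-6-pentanoylbenzoic acid | CCCCCc1cc(O)cc(O)c1Oc1cc(OC)cc(C(=O)CCCC)c1C(=O)O | target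

**Step count**

Total steps: 10. Longest linear sequence: 10 steps (1 to 19).

**Steps most likely to fail**

1. Step 5 (carries the label). Possible failures are:
   - the reversible conjugate addition may lie on the side of the reactants, because a quaternary carbon is formed next to a tertiary one;
   - alkoxide may strip a methoxycarbonyl group from 9 or 11;
   - the lactone may open and the malonate anion may then close onto the freed ester;
   - the enone may self-condense.

   Fallback with known chemistry, setting out from phenol 7 and coming back at 16: commercial olivetol (5-pentylbenzene-1,3-diol) would be benzylated (BnBr, K2CO3, DMF) to 1,3-bis(benzyloxy)-5-pentylbenzene F1. F1 would be iodinated with N-iodosuccinimide in MeCN at the ring position ortho to the pentyl group and para to a benzyloxy group to give 1,5-bis(benzyloxy)-2-iodo-3-pentylbenzene F2. F2 would then be joined to 7 in a copper-catalysed Ullmann diaryl ether synthesis (CuI, picolinic acid, K3PO4, DMSO, 100 °C) to give 16 directly, replacing steps 4 to 8. This coupling is hindered on both partners, which is why it is kept as the reserve and not the main route.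

2. Step 7. The iodine that is regenerated throughout the reaction may iodinate the electron-rich ring positions, or the dehydrogenation may stall at a partly unsaturated stage. Fallback, setting out from 14 and coming back at 15: one equivalent of Br2 in DMF at 0 °C should be consumed by the doubly activated carbon between the two carbonyl groups (C5') and give 2-bromo-4-aryloxy-5-pentylcyclohexane-1,3-dione F3. Warming F3 in the same solvent to about 120 °C should move the bromine to C3' under HBr catalysis and eliminate HBr, giving 15. This replaces a catalytic oxidation, with its oxidant always present, by a stoichiometric halogenation at one defined carbon followed by a separate thermal elimination.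

3. Step 9. Permanganate may over-oxidise the benzyl ether methylene groups, the electron-rich rings or the enolisable ketone that is formed, and the hydroxy acid may relactonise if the pH drops before oxidation. Fallback, setting out from 16 and coming back at 18: 16 would be opened with KOH (1.05 equiv) to the potassium salt 17, which is dried and alkylated on the carboxylate with MeI in DMF to give methyl 2-[2,4-bis(benzyloxy)-6-pentylphenoxy]-6-(1-hydroxypentyl)-4-methoxybenzoate F4. F4 would be oxidised at once with Dess–Martin periodinane (CH2Cl2, NaHCO3) to methyl 2-[2,4-bis(benzyloxy)-6-pentylphenoxy]-4-methoxy-6-pentanoylbenzoate F5. LiOH in THF/H2O would then hydrolyse F5 to 18, helped by the neighbouring ketone.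

**Further compounds**

F1 | step 5 | 1,3-bis(benzyloxy)-5-pentylbenzene | CCCCCc1cc(OCc2ccccc2)cc(OCc2ccccc2)c1
F2 | step 5 | 1,5-bis(benzyloxy)-2-iodo-3-pentylbenzene | CCCCCc1cc(OCc2ccccc2)cc(OCc2ccccc2)c1I
F3 | step 7 | 2-bromo-4-[(3-butyl-5-methoxy-1-oxo-1,3-dihydro-2-benzofuran-7-yl)oxy]-5-pentylcyclohexane-1,3-dione | CCCCCC1CC(=O)C(Br)C(=O)C1Oc1cc(OC)cc2c1C(=O)OC2CCCC
F4 | step 9 | methyl 2-[2,4-bis(benzyloxy)-6-pentylphenoxy]-6-(1-hydroxypentyl)-4-methoxybenzoate | CCCCCc1cc(OCc2ccccc2)cc(OCc2ccccc2)c1Oc1cc(OC)cc(C(O)CCCC)c1C(=O)OC
F5 | step 9 | methyl 2-[2,4-bis(benzyloxy)-6-pentylphenoxy]-4-methoxy-6-pentanoylbenzoate | CCCCCc1cc(OCc2ccccc2)cc(OCc2ccccc2)c1Oc1cc(OC)cc(C(=O)CCCC)c1C(=O)OC
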